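in all of them: substrate 20 mM
- dusk: reagent 16 mM; the very flask that is asked about, followed so far
- noon: reagent 8 mM; run made earlier
- flask: reagent 16.0 mM; time 15 d

| run | time / d | intermediate / % | product / % | substrate / % |
|---|---|---|---|---|
| dusk | 0.167 | 12.0 | 1.3 | 83.6 |
| dusk | 0.500 | 21.2 | 8.0 | 68.0 |
| dusk | 1.67 | 14.7 | 36.3 | 45.9 |
| dusk | 5.00 | 6.2 | 62.7 | 31.6 |
| noon | 0.167 | 6.5 | 0.7 | 92.5 |
| noon | 0.500 | 13.1 | 4.9 | 83.3 |
| noon | 1.67 | 6.6 | 19.3 | 69.8 |
| noon | 6.00 | 0.9 | 38.3 | 62.9 |

(standard deviation of a reading: 1 percentage point)

- when, up to 15 d, the flask holds most intermediate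
- the amount of intermediate, in percent of the substrate charged, at that time

- the numbers in the tables scatter by 1 percentage point (one standard deviation)

I began with an easy division: reagent charged over substrate charged, the charge ratio, 0.800 for dusk and 0.400 for noon. It marks the end state, with reagent as the limiting reagent. At its last reading, noon held 39.2 % as intermediate plus product, close to its ratio.

Next I read 26.5 % for dusk and 32.8 % for noon as the peak share, the highest intermediate reading as a fraction of the charge ratio. These readings differ, so one number was not enough, and I turned to the dusk readings, since dusk is this flask. Substrate lost per product gained was 2.33 up to 0.500 d and 0.781 after it. So on average dusk gained intermediate before that reading and lost it afterwards, and I put the peak just past that reading, near its 21.2 %.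

The forecast said 0.65 d and 22 %: “the peak is near 0.65 d”.

The flask peaked at 0.636 d with 21.5 %, a peak share of 26.9 %.

    released group → by-product carried off (k = 6.53 × 10⁻⁴ min⁻¹)
    intermediate ⇌ product + released group (K = 0.0270 M, k = 9.90 × 10⁻⁴ min⁻¹)
    substrate + reagent ⇌ intermediate (K = 150 L mol⁻¹, k = 0.0474 L mol⁻¹ min⁻¹)

At 0.757 d, the forward half-life of intermediate in this flask was 0.49 d, shorter than the 0.63 d forward half-life of substrate at the charges. On the ratio 0.320 equiv, the peak shares read at dusk and noon gave 8.48 % and 10.5 %, and the neighbour charged with 6.4 mM of reagent peaked at 9.66 %.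

The runs stem from a simulated flask with constants of no real substance.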